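The constants were set for the occasion; no experiment stands behind them.

When you come back at 20 min the dosing will be long over, and the flasks will show what their slower steps have made of the charge. This note says what to expect in each one.

    starting complex + incoming ligand ⇌ leaving ligand + complex with one exchanged (K1 = 80, k1 = 0.014 L mol⁻¹ s⁻¹)
    complex with one exchanged + incoming ligand ⇌ leaving ligand + complex with two exchanged (K2 = 3.7, k2 = 0.041 L mol⁻¹ s⁻¹)
    complex with two exchanged + incoming ligand ⇌ leaving ligand + complex with three exchanged (K3 = 0.39, k3 = 0.0047 L mol⁻¹ s⁻¹)
    complex with three exchanged + incoming ligand ⇌ leaving ligand + complex with four exchanged (K4 = 2.3, k4 = 0.0070 L mol⁻¹ s⁻¹)
    complex with one exchanged ⇌ isomer of the product (K5 = 0.37, k5 = 0.016 s⁻¹)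
    2 starting complex → homo dimer (k6 = 0.0068 L mol⁻¹ s⁻¹)

| flask | starting complex | incoming ligand | time | remark |
|---|---|---|---|---|
| south | 1.0 M | 0.600 equiv (in portions, 4) | 20 min | the portions of incoming ligand follow each other after 0.80 s, the first at the start |
| south-west | 1.0 M | 0.600 equiv (in portions, 4) | 20 min | the portions of incoming ligand follow each other after 1.5 s, the first at the start |
| south-east | 1.0 M | 0.600 equiv (in portions, 4) | 20 min | the portions of incoming ligand follow each other after 3.0 s, the first at the start |
| north-east | 1.0 M | 0.600 equiv (in portions, 4) | 20 min | the portions of incoming ligand follow each other after 6.0 s, the first at the start |

- a species is counted by the starting complex in it: one homo dimer counts as two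
- a doubled species enters its step squared and goes two at a time
- "hardly changes" means that all values lie within two and a half points (for a concentration: within two and a half percent of the largest)
- run time (south): 20 min

- amount of complex with one exchanged at the end, in percent of the starting complex charged for south, south-west, south-east, north-east, in this order
- how the row runs (rises all the way / falls all the way / hardly changes / rises, then falls / falls, then rises)

Each flask holds starting complex, and the incoming ligand goes in by portions. From the first moment the starting complex has two ways out, the dimer step and the first exchange. With the whole ligand charge present, the dimer step outruns the first exchange by a ratio of 1.62, and that ratio is larger while ligand is still held back. The rate of the dimer step contains no ligand, so spacing the portions adds no new path; it tilts this split while dosing lasts.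

How long is that? The last portion goes in after 2.40 s in south and after 18.0 s in north-east. The first half-life of the starting complex by the dimer step alone is 73.5 s, so the north-east window is a quarter of it. The window over the window plus that half-life gives 3.16 % for south and 19.7 % for north-east. We call this the dosing share: the part of the starting complex that the dimer step alone takes before the last portion.

Even the north-east window is shorter than that half-life, so the split is tilted for a small part of the starting complex. Leave the spacing of the portions alone: we expect a row that hardly changes and sinks a little from south to north-east.

The forecast gives 20.3 %, 20.2 %, 20 % and 19.6 %, a row that hardly changes, reading the runs as “nearly the same charge at once”.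

The flasks give 20.3 %, 20.2 %, 19.9 % and 19.3 %, and the row hardly changes. In south, the gradual adding makes no difference to the end amount. In north-east, the dosing share of 19.7 % stands beside 18.8 % of homo dimer at 0.300 min, just before the last addition. In south-east the window is 9.00 s, which gives a share of 10.9 %, and the homo dimer stood at 10.6 % at 0.150 min.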